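**Retrosynthetic overview**

1. Target 11 is a 2H-chromen-6-ol. Its pyran ring (O1, C2, C3, C4, C4a, C8a) is fused to a benzene ring in which O1 on C8a stands para to the C6 hydroxyl. This lets the benzene ring be written as a 2,5-cyclohexadienone (C6 as carbonyl) with C8a as an sp3 spiro carbon carrying O1 and C4, next to a free CH at C4a; this is the feature that makes the key step possible.
2. Key disconnection C4–C4a: the six-membered pyran ring is not closed directly. It arises by 1,2-shift of the alkenyl carbon C4 from C8a to C4a (dienone–phenol ring expansion) in the five-membered spiro-2,5-dihydrofuran dienone 10. Dienone 10 forms in the same flask from the monocyclic Z-allylic alcohol phenol 9 by PhI(OAc)2 dearomatisation (O1–C8a bond).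
3. Phenol 9 comes from Z-semihydrogenation of aryl alkynol 8, which comes from Sonogashira union of 4-iodo-2,5-dimethylphenol 7 with the C20 alkynol 5 (aryl–C4 bond first made at the later C8a).
4. C2 is set as a C–O stereocentre by Katsuki–Sharpless epoxidation of natural phytol 1, which already holds C4′ and C8′, and is carried through epoxy chloride 3 to alkynol 5; no bond to C2 is broken afterwards.
5. Ring order: benzene ring (bought) → five-membered spiro ring (transient) → six-membered pyran ring by expansion; no protecting groups.

Key step: step 7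

Remark on the chemistry: read from the SMILES, the target is the (2S,4′R,8′R) isomer. Natural (E)-(7R,11R)-phytol, sold as a single isomer of natural origin, is assumed as the commercial source of the side chain.

**Route**

Step 1
Reactants: 1 natural phytol, (2E,7R,11R)-3,7,11,15-tetramethylhexadec-2-en-1-ol
Product: 2 (2S,3S)-2,3-epoxyphytol, [(2S,3S)-3-methyl-3-[(4R,8R)-4,8,12-trimethyltridecyl]oxiran-2-yl]methanol
Conditions: Ti(OiPr)4 (10 mol%), L-(+)-diisopropyl tartrate (12 mol%), t-BuOOH (2 equiv), 4 Å MS, CH2Cl2, −20 °C
Reagents that add atoms: tert-butyl hydroperoxide, CC(C)(C)OO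
Why: Katsuki–Sharpless asymmetric epoxidation of an E-trisubstituted allylic alcohol, in which the titanium complex of the L-(+)-tartrate should deliver oxygen to the face that gives the (2S,3S)-epoxide (reagent control, as with other E-allylic alcohols), so that the later C2 is fixed as a C–O stereocentre while the remote 7R and 11R centres are untouched.

Step 2
Reactants: 2 (2S,3S)-2,3-epoxyphytol
Product: 3 epoxy chloride, (2S,3R)-3-(chloromethyl)-2-methyl-2-[(4R,8R)-4,8,12-trimethyltridecyl]oxirane
Conditions: PPh3 (1.3 equiv), CCl4, NaHCO3 (solid), reflux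
Reagents that add atoms: carbon tetrachloride, ClC(Cl)(Cl)Cl
Why: Appel reaction, displacing the primary hydroxyl by chloride at a CH2 carbon under buffered conditions that should leave the trisubstituted epoxide intact; the changed descriptor at the CH carbon reflects only a change of CIP priorities.

Step 3
Reactants: 3 epoxy chloride
Product: 5 (3S,7R,11R)-3,7,11,15-tetramethylhexadec-1-yn-3-ol, via chlorovinyl alkoxide 4 (not isolated)
Conditions: LiN(iPr)2 (3.5 equiv), THF, −35 °C → rt; aq. NH4Cl
Reagents that add atoms: none
Why: Base-induced double elimination of a 2,3-epoxy chloride to a propargylic alcohol (deprotonation at CH2Cl with β-elimination opening of the epoxide to alkoxide 4, then dehydrochlorination and acetylide formation), in which the C–O bond at the fully substituted carbon is never broken, so the (S) epoxide carbon becomes the (3S) carbinol.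

Step 4
Reactants: 6 2,5-dimethylphenol
Product: 7 4-iodo-2,5-dimethylphenol
Conditions: N-iodosuccinimide (1.0 equiv), TsOH·H2O (10 mol%), MeCN, 0 °C → rt
Reagents that add atoms: N-iodosuccinimide, O=C1CCC(=O)N1I
Why: Electrophilic aromatic iodination, expected at the position para to the hydroxyl, which is the most activated and least hindered carbon of the ring; any ortho isomer should be removable by crystallisation.

Step 5
Reactants: 5 (3S,7R,11R)-3,7,11,15-tetramethylhexadec-1-yn-3-ol; 7 4-iodo-2,5-dimethylphenol
Product: 8 4-[(3S,7R,11R)-3-hydroxy-3,7,11,15-tetramethylhexadec-1-yn-1-yl]-2,5-dimethylphenol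
Conditions: PdCl2(PPh3)2 (3 mol%), CuI (5 mol%), Et3N, THF, 45 °C, argon
Reagents that add atoms: none
Why: Sonogashira coupling of an aryl iodide with a terminal alkyne, which should tolerate the free phenol and the tertiary alcohol and does not touch the carbinol stereocentre.

Step 6
Reactants: 8 4-[(3S,7R,11R)-3-hydroxy-3,7,11,15-tetramethylhexadec-1-yn-1-yl]-2,5-dimethylphenol
Product: 9 4-[(1Z,3S,7R,11R)-3-hydroxy-3,7,11,15-tetramethylhexadec-1-en-1-yl]-2,5-dimethylphenol
Conditions: H2 (1 atm), Pd/CaCO3 poisoned with Pb(OAc)2 (Lindlar catalyst), quinoline, EtOAc, rt, stopped after one equivalent of H2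
Reagents that add atoms: none
Why: Lindlar semihydrogenation, whose syn delivery of hydrogen on the poisoned palladium surface should give the Z-alkene that holds the tertiary hydroxyl within reach of the ipso carbon of the phenol.

Step 7
Reactants: 9 4-[(1Z,3S,7R,11R)-3-hydroxy-3,7,11,15-tetramethylhexadec-1-en-1-yl]-2,5-dimethylphenol
Product: 11 (2S)-2,5,8-trimethyl-2-[(4R,8R)-4,8,12-trimethyltridecyl]-2H-chromen-6-ol, via spiro-trienone 10 (not isolated)
Conditions: PhI(OAc)2 (1.0 equiv), CH2Cl2, −20 °C; then BF3·OEt2 (1.5 equiv), −78 → −20 °C; aq. NaHCO3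
Reagents that add atoms: none
Why: Oxidation of the phenol by hypervalent iodine (ligand exchange on PhI(OAc)2, loss of PhI) makes the ipso carbon electrophilic, and the tertiary hydroxyl, held close by the Z-alkene, adds to it in a 5-exo-trig closure that forms O1–C8a and the five-membered spiro-2,5-dihydrofuran ring of 10 (O1, C2, C3, C4, C8a); this is the well-known dearomatising spiroetherification of 4-(3-hydroxyalkyl)phenols. BF3 then binds the dienone oxygen (the later C6 oxygen), the alkenyl carbon C4 shifts from C8a to the neighbouring CH carbon C4a, and loss of the C4a proton restores the aromatic ring, so the six-membered pyran ring is closed by 1,2-shift ring expansion of the five-membered ring and not by a cyclisation; the closest known reaction type is the acid-mediated dienone–phenol rearrangement of 4-spiro-cyclohexadienones, hetero-spiro[4.5]trienones included, to 6-hydroxy benzo-fused six-membered rings. No new permanent stereocentre is formed: none of the four bonds at C2 is broken, so its (S) configuration from step 1 is carried over, and the spiro carbon of 10 is a passing stereocentre whose two epimers both end in 11. The step needs carbon and not oxygen to migrate, which the substrate secures because O1, staying on C8a, stabilises the arenium ion left behind as an oxocarbenium ion and because an sp2 carbon has a high migratory aptitude; it also needs migration to C4a and not to the methyl-bearing C8, which is secured because only the C4a adduct can lose a proton while the C8 adduct can only shift back. Oxidant and acid are added one after the other, PhI(OAc)2 being the limiting reagent, because the hydroquinone monoether 11 would be oxidised more easily than 9.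

**Compound list**

1 | natural phytol, (2E,7R,11R)-3,7,11,15-tetramethylhexadec-2-en-1-ol | OC/C=C(\C)CCC[C@H](C)CCC[C@H](C)CCCC(C)C | starting material
2 | (2S,3S)-2,3-epoxyphytol, [(2S,3S)-3-methyl-3-[(4R,8R)-4,8,12-trimethyltridecyl]oxiran-2-yl]methanol | OC[C@@H]1O[C@@]1(C)CCC[C@H](C)CCC[C@H](C)CCCC(C)C | intermediate
3 | (2S,3R)-3-(chloromethyl)-2-methyl-2-[(4R,8R)-4,8,12-trimethyltridecyl]oxirane | ClC[C@@H]1O[C@@]1(C)CCC[C@H](C)CCC[C@H](C)CCCC(C)C | intermediate
4 | lithium (3S,7R,11R)-1-chloro-3,7,11,15-tetramethylhexadec-1-en-3-olate, alkene geometry not fixed | ClC=C[C@]([O-])(C)CCC[C@H](C)CCC[C@H](C)CCCC(C)C.[Li+] | intermediate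
5 | (3S,7R,11R)-3,7,11,15-tetramethylhexadec-1-yn-3-ol | C#C[C@](O)(C)CCC[C@H](C)CCC[C@H](C)CCCC(C)C | intermediate
6 | 2,5-dimethylphenol | Cc1ccc(C)c(O)c1 | starting material
7 | 4-iodo-2,5-dimethylphenol | Cc1cc(O)c(C)cc1I | intermediate
8 | 4-[(3S,7R,11R)-3-hydroxy-3,7,11,15-tetramethylhexadec-1-yn-1-yl]-2,5-dimethylphenol | Cc1cc(O)c(C)cc1C#C[C@](O)(C)CCC[C@H](C)CCC[C@H](C)CCCC(C)C | intermediate
9 | 4-[(1Z,3S,7R,11R)-3-hydroxy-3,7,11,15-tetramethylhexadec-1-en-1-yl]-2,5-dimethylphenol | Cc1cc(O)c(C)cc1/C=C\[C@](O)(C)CCC[C@H](C)CCC[C@H](C)CCCC(C)C | intermediate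
10 | (2S)-2,6,9-trimethyl-2-[(4R,8R)-4,8,12-trimethyltridecyl]-1-oxaspiro[4.5]deca-3,6,9-trien-8-one, both epimers at the spiro carbon | CC1=CC2(C=C[C@](C)(CCC[C@H](C)CCC[C@H](C)CCCC(C)C)O2)C(C)=CC1=O | intermediate
11 | (2S)-2,5,8-trimethyl-2-[(4R,8R)-4,8,12-trimethyltridecyl]-2H-chromen-6-ol | Cc1cc(O)c(C)c2c1O[C@@](C)(CCC[C@H](C)CCC[C@H](C)CCCC(C)C)C=C2 | target

**Step count and risks**

Total step count: 7. Longest linear sequence: 6 steps (steps 1, 2, 3, 5, 6, 7, from phytol).

Steps most likely to fail:

Step 7. The Lewis acid may ionise the tertiary allylic C2–O1 bond of 10 or 11, which would erode the configuration at C2 or lead to elimination. Oxidant not yet consumed may over-oxidise the electron-rich product. The 1,2-shift may also be slow at the temperature the product tolerates. The fallback sets out from 8, keeps the same ring expansion at the saturated oxidation level, where no allylic C–O bond exists and the oxidant is removed by isolation, and comes back to the route at 11. Full hydrogenation of 8 (H2, Pd/C, EtOAc) should give the saturated carbinol phenol F1. PhI(OAc)2 in MeCN at 0 °C should give the isolable spiro-tetrahydrofuran dienone F2. BF3·OEt2 in CH2Cl2 should effect the dienone–phenol ring expansion by 1,2-shift of the CH2 carbon to the (2S)-chromanol F3. Acetylation (Ac2O, pyridine) should give the chromanyl acetate F4. Dehydrogenation with DDQ (dioxane, reflux) should give the 3,4-dehydro acetate F5. Methanolysis (K2CO3, MeOH, argon) should then give 11.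

Step 3. The amide base may open the hindered, fully substituted epoxide as a nucleophile instead of deprotonating the CH2Cl group, or the sequence may stall after the first elimination at the chlorovinyl stage. The fallback sets out from 3, avoids the alkyne altogether and comes back to the route at 9. NaI and Zn dust in refluxing MeOH (Finkelstein exchange, then reductive opening of the epoxy iodide) should give (3S)-isophytol F6. A Heck reaction of it with 7 (Pd(OAc)2, Bu4NCl, NaHCO3, DMF, 80 °C) should give the E-styrenyl carbinol F7. Sensitised E-to-Z photoisomerisation (Ir(ppy)3, blue LEDs, MeCN), which should favour the twisted Z-styrene, would then give 9.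

Step 6. Hydrogen uptake may run on to the saturated chain, and the Z-alkene may isomerise to the E-alkene on the catalyst surface; the E-isomer cannot spirocyclise. The fallback sets out from 8 and comes back at 9 without new compounds. It replaces catalytic hydrogenation by an electron-transfer cis-reduction with zinc activated by Cu(OAc)2 and AgNO3 in MeOH/H2O, a manifold that reduces conjugated alkynes but should not reduce the resulting alkene.

Further compounds
F1 | step 7 | 4-[(3S,7R,11R)-3-hydroxy-3,7,11,15-tetramethylhexadecyl]-2,5-dimethylphenol | Cc1cc(O)c(C)cc1CC[C@](O)(C)CCC[C@H](C)CCC[C@H](C)CCCC(C)C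
F2 | step 7 | (2S)-2,6,9-trimethyl-2-[(4R,8R)-4,8,12-trimethyltridecyl]-1-oxaspiro[4.5]deca-6,9-dien-8-one, both epimers at the spiro carbon | CC1=CC2(CC[C@](C)(CCC[C@H](C)CCC[C@H](C)CCCC(C)C)O2)C(C)=CC1=O
F3 | step 7 | (2S)-2,5,8-trimethyl-2-[(4R,8R)-4,8,12-trimethyltridecyl]chroman-6-ol | Cc1cc(O)c(C)c2c1O[C@@](C)(CCC[C@H](C)CCC[C@H](C)CCCC(C)C)CC2
F4 | step 7 | (2S)-2,5,8-trimethyl-2-[(4R,8R)-4,8,12-trimethyltridecyl]chroman-6-yl acetate | Cc1cc(OC(C)=O)c(C)c2c1O[C@@](C)(CCC[C@H](C)CCC[C@H](C)CCCC(C)C)CC2
F5 | step 7 | (2S)-2,5,8-trimethyl-2-[(4R,8R)-4,8,12-trimethyltridecyl]-2H-chromen-6-yl acetate | Cc1cc(OC(C)=O)c(C)c2c1O[C@@](C)(CCC[C@H](C)CCC[C@H](C)CCCC(C)C)C=C2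
F6 | step 3 | (3S,7R,11R)-3,7,11,15-tetramethylhexadec-1-en-3-ol | C=C[C@](O)(C)CCC[C@H](C)CCC[C@H](C)CCCC(C)C
F7 | step 3 | 4-[(1E,3S,7R,11R)-3-hydroxy-3,7,11,15-tetramethylhexadec-1-en-1-yl]-2,5-dimethylphenol | Cc1cc(O)c(C)cc1/C=C/[C@](O)(C)CCC[C@H](C)CCC[C@H](C)CCCC(C)C
F0 | step 6 | none | none
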